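**Retrosynthetic overview**

1. Target ⇐ reduction of the C9 ester of an all-cis 2-aryl-4-benzyl-tetrahydrofuran-3-carboxylate.
2. All-cis ester ⇐ syn-hydrogenation of the C7=C8 bond of a 2-aryl-4-benzyl-4,5-dihydrofuran-3-carboxylate from the face opposite the C8′ benzyl group, which sets C7 and C8 together from C8′.
3. Dihydrofuran ⇐ closure of the 7-O-9′ bond by attack of the C9′ hydroxyl on the electrophilic benzylic C7 of an open 8–8′-linked C6C3–C6C3 chain, the ring closure of lignan biosynthesis, with C7 held at the ketone level so that its configuration is not fixed at this point.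
4. Open chain ⇐ 8–8′ bond by enantioselective radical coupling of two phenylpropanoid units: the C8 radical of a 3,4,5-trimethoxybenzoylacetate and the chiral enamine of 3-(3,4-dimethoxyphenyl)propanal; C8′ (R) is the only centre set by a catalyst.
5. Ring order: only one ring is made, the tetrahydrofuran, after the 8–8′ bond and before C7 and C8 are set.

Assumption: aldehyde 3 is bought as a catalogue compound, and the (2R,5S)-imidazolidinone is taken to give the (R)-aldehyde as it does with bromomalonates; if the first run shows the opposite sense, the (2S,5R) catalyst is used with nothing else changed.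

The target is the all-cis (2R,3R,4R) tetrahydrofuran (lignan numbering 7R,8R,8′R).

**Route**

Step 1
Reactants: 1 ethyl 3-oxo-3-(3,4,5-trimethoxyphenyl)propanoate
Product: 2 ethyl 2-bromo-3-oxo-3-(3,4,5-trimethoxyphenyl)propanoate (racemic)
Conditions: NBS (1.05 equiv), NH4OAc (10 mol%), Et2O, 25 °C
Reagents that add atoms: N-bromosuccinimide, O=C1CCC(=O)N1Br
Why: Ammonium acetate-catalysed enol bromination of the β-keto ester at the active methylene (C8) is far faster than bromination of the carbonyl-deactivated trimethoxyaryl ring, and it turns C8 into a radical precursor without creating any stereocentre that matters.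

Step 2
Reactants: 2 ethyl 2-bromo-3-oxo-3-(3,4,5-trimethoxyphenyl)propanoate; 3 3-(3,4-dimethoxyphenyl)propanal (2 equiv)
Product: 5 ethyl (3R)-4-(3,4-dimethoxyphenyl)-3-(hydroxymethyl)-2-(3,4,5-trimethoxybenzoyl)butanoate (C2 epimers), via keto aldehyde 4 (not isolated)
Conditions: Ru(bpy)3Cl2 (0.5 mol%), (2R,5S)-2-tert-butyl-3,5-dimethylimidazolidin-4-one·TfOH (20 mol%), 2,6-lutidine, DMF, blue LEDs, 23 °C; then MeOH, NaBH4, −40 °C
Reagents that add atoms: none
Why: In this Nicewicz–MacMillan photoredox organocatalytic α-alkylation of an aldehyde, photoreduced Ru(bpy)3Cl2 cleaves the C–Br bond of 2 to an electrophilic C8 radical (a hybrid of the bromomalonate and phenacyl bromide radicals that are established partners) which adds to the unshielded face of the (E)-enamine formed from 3 and the imidazolidinone, making the 8–8′ bond and setting C8′ as R, and NaBH4 at −40 °C then reduces only the aldehyde of 4 so that C8′ can no longer epimerise or be lost by furan formation, while C8 is an epimer mixture that is erased in step 3.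

Step 3
Reactants: 5 ethyl (3R)-4-(3,4-dimethoxyphenyl)-3-(hydroxymethyl)-2-(3,4,5-trimethoxybenzoyl)butanoate
Product: 7 ethyl (4R)-4-(3,4-dimethoxybenzyl)-2-(3,4,5-trimethoxyphenyl)-4,5-dihydrofuran-3-carboxylate, via cyclic hemiketal 6 (not isolated)
Conditions: p-TsOH·H2O (10 mol%), EtOH, 3 Å MS, 60 °C
Reagents that add atoms: none
Why: Acid-catalysed 5-exo hemiketalisation of the C9′ hydroxyl onto the C7 ketone followed by loss of water (cyclodehydration) gives the push–pull β-alkoxyacrylate, the known thermodynamic sink of γ-hydroxy β-keto esters and of α-acyl butyrolactones in acidic ethanol, which also re-opens any lactonised material, and in it C8 is sp2 while C8′ is untouched.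

Step 4
Reactants: 7 ethyl (4R)-4-(3,4-dimethoxybenzyl)-2-(3,4,5-trimethoxyphenyl)-4,5-dihydrofuran-3-carboxylate
Product: 8 ethyl (2R,3S,4R)-4-(3,4-dimethoxybenzyl)-2-(3,4,5-trimethoxyphenyl)tetrahydrofuran-3-carboxylate (all-cis)
Conditions: H2 (20 bar), 10% Pd/C, EtOAc, 40 °C
Reagents that add atoms: none
Why: Heterogeneous syn-hydrogenation of the tetrasubstituted enol-ether double bond takes place on the face opposite the C8′ benzyl group, which A(1,2) strain with the ester holds pseudo-axial, so both hydrogens enter trans to it and C7 (R) and C8 are set all-cis to C8′ in one operation, while the aryl ethers and ester are inert and the new benzylic C–O bond is slow to cleave in neutral ethyl acetate.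

Step 5
Reactants: 8 ethyl (2R,3S,4R)-4-(3,4-dimethoxybenzyl)-2-(3,4,5-trimethoxyphenyl)tetrahydrofuran-3-carboxylate
Product: 9 [(2R,3R,4R)-4-(3,4-dimethoxybenzyl)-2-(3,4,5-trimethoxyphenyl)tetrahydrofuran-3-yl]methanol
Conditions: LiAlH4, THF, −20 to 0 °C; then H2O, aq NaOH
Reagents that add atoms: none
Why: Hydride reduction of the ester to the primary alcohol is faster than enolisation at low temperature, so C8 is not epimerised (its descriptor changes from S to R only because the substituent priorities change), and the basic work-up keeps the acid-sensitive 2-aryl ether intact.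

**Compound list**

1 | ethyl 3-oxo-3-(3,4,5-trimethoxyphenyl)propanoate | CCOC(=O)CC(=O)c1cc(OC)c(OC)c(OC)c1 | starting material
2 | ethyl 2-bromo-3-oxo-3-(3,4,5-trimethoxyphenyl)propanoate (racemic) | CCOC(=O)C(Br)C(=O)c1cc(OC)c(OC)c(OC)c1 | intermediate
3 | 3-(3,4-dimethoxyphenyl)propanal | COc1ccc(CCC=O)cc1OC | starting material
4 | ethyl (3R)-4-(3,4-dimethoxyphenyl)-3-formyl-2-(3,4,5-trimethoxybenzoyl)butanoate (C2 epimers) | COc1ccc(C[C@@H](C=O)C(C(=O)OCC)C(=O)c2cc(OC)c(OC)c(OC)c2)cc1OC | intermediate
5 | ethyl (3R)-4-(3,4-dimethoxyphenyl)-3-(hydroxymethyl)-2-(3,4,5-trimethoxybenzoyl)butanoate (C2 epimers) | COc1ccc(C[C@@H](CO)C(C(=O)OCC)C(=O)c2cc(OC)c(OC)c(OC)c2)cc1OC | intermediate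
6 | ethyl (4R)-4-(3,4-dimethoxybenzyl)-2-hydroxy-2-(3,4,5-trimethoxyphenyl)tetrahydrofuran-3-carboxylate (C2 and C3 mixture) | COc1ccc(C[C@H]2COC(O)(c3cc(OC)c(OC)c(OC)c3)C2C(=O)OCC)cc1OC | intermediate
7 | ethyl (4R)-4-(3,4-dimethoxybenzyl)-2-(3,4,5-trimethoxyphenyl)-4,5-dihydrofuran-3-carboxylate | COc1ccc(C[C@H]2COC(c3cc(OC)c(OC)c(OC)c3)=C2C(=O)OCC)cc1OC | intermediate
8 | ethyl (2R,3S,4R)-4-(3,4-dimethoxybenzyl)-2-(3,4,5-trimethoxyphenyl)tetrahydrofuran-3-carboxylate | COc1ccc(C[C@H]2CO[C@@H](c3cc(OC)c(OC)c(OC)c3)[C@H]2C(=O)OCC)cc1OC | intermediate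
9 | [(2R,3R,4R)-4-(3,4-dimethoxybenzyl)-2-(3,4,5-trimethoxyphenyl)tetrahydrofuran-3-yl]methanol | COc1ccc(C[C@H]2CO[C@@H](c3cc(OC)c(OC)c(OC)c3)[C@H]2CO)cc1OC | target

**Step count and risk**

Total steps: 5. Longest linear sequence: 5 (1 → 2 → 5 → 7 → 8 → 9).

Most likely to fail, first: step 2. α-Bromo-β-keto esters of this kind are not a documented bromide class for the photoredox alkylation. Compound 2 is more acidic and a better bromine donor than a bromomalonate, so bromine transfer to the enamine, disproportionation of 2 under lutidine, or simple reduction of the radical may compete, and the enantiomeric excess is untested. The fallback makes the 8–8′ bond by polar allylic substitution; it sets out from 1 and comes back at 5. Cross-metathesis of commercial methyl eugenol with allyl methyl carbonate (second-generation Grubbs catalyst, RuCl2(=CHPh)(H2IMes)(PCy3), CH2Cl2, 40 °C) gives (E)-4-(3,4-dimethoxyphenyl)but-2-en-1-yl methyl carbonate F1. Branched-selective asymmetric allylic alkylation of 1 with F1 ([Ir(cod)Cl]2, a Feringa-type phosphoramidite of the enantiomer that gives the 3S product, THF) gives ethyl (3S)-3-(3,4-dimethoxybenzyl)-2-(3,4,5-trimethoxybenzoyl)pent-4-enoate F2, with C8′ set by the ligand. Ozonolysis of the vinyl group with NaBH4 work-up at −40 °C turns it into the CH2OH of 5.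

Second: step 4. The tetrasubstituted push–pull alkene may be sluggish on Pd/C. Longer exposure risks hydrogenolysis of the new benzylic C–O bond or double-bond migration, which would erode C8′; Rh/Al2O3 is the catalyst variation to try first. The fallback sets C7 by hydride delivery to an oxocarbenium ion instead; it sets out from 5 and comes back at 9. Catalytic DBU in toluene lactonises 5 and equilibrates C8 to the trans lactone (3S,4R)-4-(3,4-dimethoxybenzyl)-3-(3,4,5-trimethoxybenzoyl)dihydrofuran-2(3H)-one F3. LiBH4 reduces ketone and lactone to (2R,3R)-2-(3,4-dimethoxybenzyl)-3-[hydroxy(3,4,5-trimethoxyphenyl)methyl]butane-1,4-diol F4. MnO2 in CH2Cl2 re-oxidises only the benzylic alcohol, and the ketone closes to (3R,4R)-4-(3,4-dimethoxybenzyl)-3-(hydroxymethyl)-2-(3,4,5-trimethoxyphenyl)tetrahydrofuran-2-ol F5. Et3SiH with BF3·OEt2 in CH2Cl2 at −78 °C then delivers hydride to the 2-aryl oxocarbenium ion from the face opposite the cis C8 and C8′ substituents and gives 9. The temperature must stay low, because the ketone and oxocarbenium stages can epimerise C8.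

Third: step 5. The all-cis ester is hindered; if the reduction needs warming, an aluminium enolate could epimerise C8 to the trans ester or open the ring by β-elimination of the C7 oxygen. The fallback reduces the ester while C8 is still sp2; it sets out from 7 and comes back at 9. i-Bu2AlH in CH2Cl2 at −78 °C gives [(4R)-4-(3,4-dimethoxybenzyl)-2-(3,4,5-trimethoxyphenyl)-4,5-dihydrofuran-3-yl]methanol F6. Homogeneous hydrogenation with [Ir(cod)(PCy3)(py)]PF6 in CH2Cl2 adds hydrogen anti to the C8′ benzyl group and gives 9 directly; this catalyst is chosen to avoid allylic and benzylic C–O hydrogenolysis.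

**Further compounds**

F1 | step 2 | (E)-4-(3,4-dimethoxyphenyl)but-2-en-1-yl methyl carbonate | COC(=O)OC/C=C/Cc1ccc(OC)c(OC)c1
F2 | step 2 | ethyl (3S)-3-(3,4-dimethoxybenzyl)-2-(3,4,5-trimethoxybenzoyl)pent-4-enoate (C2 epimers) | COc1ccc(C[C@@H](C=C)C(C(=O)OCC)C(=O)c2cc(OC)c(OC)c(OC)c2)cc1OC
F3 | step 4 | (3S,4R)-4-(3,4-dimethoxybenzyl)-3-(3,4,5-trimethoxybenzoyl)dihydrofuran-2(3H)-one | COc1ccc(C[C@H]2COC(=O)[C@@H]2C(=O)c3cc(OC)c(OC)c(OC)c3)cc1OC
F4 | step 4 | (2R,3R)-2-(3,4-dimethoxybenzyl)-3-[hydroxy(3,4,5-trimethoxyphenyl)methyl]butane-1,4-diol (carbinol epimers) | COc1ccc(C[C@@H](CO)[C@H](CO)C(O)c2cc(OC)c(OC)c(OC)c2)cc1OC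
F5 | step 4 | (3R,4R)-4-(3,4-dimethoxybenzyl)-3-(hydroxymethyl)-2-(3,4,5-trimethoxyphenyl)tetrahydrofuran-2-ol (anomers) | COc1ccc(C[C@H]2COC(O)(c3cc(OC)c(OC)c(OC)c3)[C@H]2CO)cc1OC
F6 | step 5 | [(4R)-4-(3,4-dimethoxybenzyl)-2-(3,4,5-trimethoxyphenyl)-4,5-dihydrofuran-3-yl]methanol | COc1ccc(C[C@H]2COC(c3cc(OC)c(OC)c(OC)c3)=C2CO)cc1OC
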